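**Retrosynthetic overview**

1. The ten-membered ring is closed last by ring-closing metathesis at C1=C10, between the C1 vinyl carbinol and a 2-substituted acrolein made by α-methylenation of the C14 aldehyde.
2. C3–C4 comes from an sp3–sp2 Negishi coupling of a chiral-pool C1–C3 zinc reagent (C2 stereocentre) with a (Z)-vinyl iodide whose geometry is fixed by trans-hydroalumination/iodination.
3. Key bond C7–C8: the allylzinc from a 3-(bromomethyl)butenolide adds through its β-carbon C7 (a homoenolate equivalent) to 4,4-dimethoxybutanal. This sets C7 and C8 from C6 and unveils the α-methylene lactone; C8 is then inverted during Mitsunobu esterification.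
4. The butenolide is made by metathesis of a 2-(bromomethyl)acrylate of an alkynylation-derived carbinol (C6).
5. Ring order: butenolide, then its transposition to the α-methylene-γ-lactone in the key step, then the ten-membered carbocycle.

Assumption: positions carry the germacrane numbers of the target (lactone O on C6, C12 carbonyl, C13 exo-methylene, C14 formyl, C15 acetoxymethyl); TBS = tert-butyldimethylsilyl; (R,R)-ProPhenol is taken to give the 4S alcohol 3 (otherwise its antipode is used); the CIP label at C6 reads S while iodine sits on C4 and R afterwards, with no change in spatial arrangement.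

**Step 1**
Reactants: 1 (E)-but-2-enal; 2 tert-butyldimethyl(prop-2-yn-1-yloxy)silane
Product: 3 (2E,4S)-7-(TBS-oxy)hept-2-en-5-yn-4-ol
Conditions: Me2Zn, (R,R)-ProPhenol (20 mol%), Ph3PO (40 mol%), toluene, 4 °C
Reagents that add atoms: none
Why: Zinc–ProPhenol asymmetric alkynylation (Trost) of an enal, in which the chiral dinuclear zinc catalyst delivers the alkynyl group to one aldehyde face and sets C6, the propenyl group being a place-holder that is expelled in step 4.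

**Step 2**
Reactants: 3 (2E,4S)-7-(TBS-oxy)hept-2-en-5-yn-4-ol
Product: 5 (2E,4S,5Z)-7-(TBS-oxy)-6-iodohepta-2,5-dien-4-ol, via cyclic vinylalanate 4 (not isolated)
Conditions: NaAlH2(OCH2CH2OMe)2, THF, 0 °C; then I2, −78 °C
Reagents that add atoms: iodine, II
Why: Alkoxide-directed trans-hydroalumination of the propargylic alcohol puts H on C5 and Al on C4 in a five-membered alanate, and iodinolysis with retention gives the (Z)-vinyl iodide that fixes the C4=C5 geometry (iodine, later C3, cis to C6).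

**Step 3**
Reactants: 5 (2E,4S,5Z)-7-(TBS-oxy)-6-iodohepta-2,5-dien-4-ol; 6 2-(bromomethyl)prop-2-enoic acid
Product: 7 (2E,4S,5Z)-7-(TBS-oxy)-6-iodohepta-2,5-dien-4-yl 2-(bromomethyl)prop-2-enoate
Conditions: DIC, DMAP (5 mol%), CH2Cl2, −20 → 0 °C
Reagents that add atoms: none
Why: Steglich esterification of the secondary alcohol under neutral conditions, with no stereocentre touched.

**Step 4**
Reactants: 7 (2E,4S,5Z)-7-(TBS-oxy)-6-iodohepta-2,5-dien-4-yl 2-(bromomethyl)prop-2-enoate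
Product: 8 (5S)-3-(bromomethyl)-5-[(1Z)-3-(TBS-oxy)-2-iodoprop-1-en-1-yl]furan-2(5H)-one
Conditions: second-generation Hoveyda–Grubbs catalyst (5 mol%), toluene (5 mM), 80 °C
Reagents that add atoms: none
Why: Ring-closing metathesis of the acrylate onto the propenyl group (propene lost) gives the butenolide, the trisubstituted vinyl iodide being inert and C6 untouched.

**Step 5**
Reactants: 9 methyl 4,4-dimethoxybutanoate
Product: 10 4,4-dimethoxybutanal
Conditions: i-Bu2AlH, CH2Cl2, −78 °C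
Reagents that add atoms: none
Why: Half-reduction of the ester stops at the aldehyde because the tetrahedral aluminium hemiacetal survives at low temperature.

**Step 6 (key step)**
Reactants: 8 (5S)-3-(bromomethyl)-5-[(1Z)-3-(TBS-oxy)-2-iodoprop-1-en-1-yl]furan-2(5H)-one; 10 4,4-dimethoxybutanal
Product: 12 (4R,5S)-4-[(1S)-1-hydroxy-4,4-dimethoxybutyl]-5-[(1Z)-3-(TBS-oxy)-2-iodoprop-1-en-1-yl]-3-methylideneoxolan-2-one, via allylzinc bromide 11 (not isolated)
Conditions: Zn dust, THF/sat. aq. NH4Cl, 0 °C → rt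
Reagents that add atoms: none
Why: Barbier-type allylation in which zinc insertion gives an allylzinc that reacts through C7, the β-carbon of the unsaturated lactone (a homoenolate equivalent, so two normally electrophilic carbons, C7 and the aldehyde carbon C8, are joined), anti to the C6 side chain (trans lactone, C7) and through a Zimmerman–Traxler chair whose ring-locked E-type allyl geometry gives the anti (8S) carbinol, with the double bond transposed to the exo-methylene.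

**Step 7**
Reactants: 12 (4R,5S)-4-[(1S)-1-hydroxy-4,4-dimethoxybutyl]-5-[(1Z)-3-(TBS-oxy)-2-iodoprop-1-en-1-yl]-3-methylideneoxolan-2-one; 13 3-methylbutanoic acid
Product: 14 (1R)-1-{(2S,3R)-2-[(1Z)-3-(TBS-oxy)-2-iodoprop-1-en-1-yl]-4-methylidene-5-oxooxolan-3-yl}-4,4-dimethoxybutyl 3-methylbutanoate
Conditions: PPh3, DIAD, toluene, 0 °C → rt
Reagents that add atoms: none
Why: Mitsunobu esterification installs the isovalerate with SN2 inversion, converting the 8S carbinol into the 8R ester required by the target.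

**Step 8**
Reactants: 15 (2R)-but-3-ene-1,2-diol
Product: 16 (2R)-1-iodobut-3-en-2-ol
Conditions: I2, PPh3, imidazole, THF, 0 °C
Reagents that add atoms: iodine, II
Why: Appel-type iodination is selective for the primary hydroxyl and leaves the chiral-pool stereocentre (future C2) untouched.

**Step 9**
Reactants: 16 (2R)-1-iodobut-3-en-2-ol
Product: 17 tert-butyl{[(2R)-1-iodobut-3-en-2-yl]oxy}dimethylsilane
Conditions: TBSOTf, 2,6-lutidine, CH2Cl2, −78 °C
Reagents that add atoms: tert-butyldimethylsilyl trifluoromethanesulfonate, CC(C)(C)[Si](C)(C)OS(=O)(=O)C(F)(F)F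
Why: Fast low-temperature silylation of the secondary alcohol avoids epoxide formation from the iodohydrin and does not affect the stereocentre.

**Step 10**
Reactants: 17 tert-butyl{[(2R)-1-iodobut-3-en-2-yl]oxy}dimethylsilane; 14 (1R)-1-{(2S,3R)-2-[(1Z)-3-(TBS-oxy)-2-iodoprop-1-en-1-yl]-4-methylidene-5-oxooxolan-3-yl}-4,4-dimethoxybutyl 3-methylbutanoate
Product: 19 (1R)-1-{(2R,3R)-2-[(1E,4S)-4-(TBS-oxy)-2-(TBS-oxymethyl)hexa-1,5-dien-1-yl]-4-methylidene-5-oxooxolan-3-yl}-4,4-dimethoxybutyl 3-methylbutanoate, via alkylzinc iodide 18 (not isolated)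
Conditions: Zn dust (activated), LiCl, THF, 25 °C; then 14, Pd(P(t-Bu)3)2 (5 mol%), THF/NMP, 25 °C
Reagents that add atoms: none
Why: Negishi sp3–sp2 cross-coupling joins C3 to C4 with retention of the olefin geometry (C3 cis to C6), the C2 configuration coming from 15 and the bulky silyl ether slowing β-elimination of the zinc reagent.

**Step 11**
Reactants: 19 (1R)-1-{(2R,3R)-2-[(1E,4S)-4-(TBS-oxy)-2-(TBS-oxymethyl)hexa-1,5-dien-1-yl]-4-methylidene-5-oxooxolan-3-yl}-4,4-dimethoxybutyl 3-methylbutanoate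
Product: 20 (1R)-1-{(2R,3R)-2-[(1E,4S)-4-hydroxy-2-(hydroxymethyl)hexa-1,5-dien-1-yl]-4-methylidene-5-oxooxolan-3-yl}-4-oxobutyl 3-methylbutanoate
Conditions: 48% aq. HF, MeCN, 0 °C → rt
Reagents that add atoms: water, O
Why: Acidic fluoride cleaves both silyl ethers and hydrolyses the dimethyl acetal to the C14 aldehyde in one operation without touching a stereocentre.

**Step 12**
Reactants: 20 (1R)-1-{(2R,3R)-2-[(1E,4S)-4-hydroxy-2-(hydroxymethyl)hexa-1,5-dien-1-yl]-4-methylidene-5-oxooxolan-3-yl}-4-oxobutyl 3-methylbutanoate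
Product: 21 (1R)-1-{(2R,3R)-2-[(1E,4S)-2-(acetoxymethyl)-4-hydroxyhexa-1,5-dien-1-yl]-4-methylidene-5-oxooxolan-3-yl}-4-oxobutyl 3-methylbutanoate
Conditions: AcCl (1.05 equiv), 2,4,6-collidine, CH2Cl2, −78 °C
Reagents that add atoms: acetyl chloride, CC(=O)Cl
Why: Kinetically selective acylation of the primary allylic hydroxyl (C15) over the secondary C2 hydroxyl.

**Step 13**
Reactants: 21 (1R)-1-{(2R,3R)-2-[(1E,4S)-2-(acetoxymethyl)-4-hydroxyhexa-1,5-dien-1-yl]-4-methylidene-5-oxooxolan-3-yl}-4-oxobutyl 3-methylbutanoate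
Product: 22 (1R)-1-{(2R,3R)-2-[(1E,4S)-2-(acetoxymethyl)-4-hydroxyhexa-1,5-dien-1-yl]-4-methylidene-5-oxooxolan-3-yl}-3-formylbut-3-en-1-yl 3-methylbutanoate
Conditions: CH2=NMe2+ I− (Eschenmoser's salt), Et3N, CH2Cl2, rt
Reagents that add atoms: Eschenmoser's salt (N,N-dimethylmethyleneiminium iodide), C=[N+](C)C.[I-]
Why: Mannich reaction at C10 followed by β-elimination of dimethylamine (α-methylenation of an aldehyde) gives the 2-substituted acrolein needed for ring closure.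

**Step 14**
Reactants: 22 (1R)-1-{(2R,3R)-2-[(1E,4S)-2-(acetoxymethyl)-4-hydroxyhexa-1,5-dien-1-yl]-4-methylidene-5-oxooxolan-3-yl}-3-formylbut-3-en-1-yl 3-methylbutanoate
Product: 23 (3aR,4R,6E,8S,10E,11aR)-10-(acetoxymethyl)-6-formyl-8-hydroxy-3-methylidene-2-oxo-2,3,3a,4,5,8,9,11a-octahydrocyclodeca[b]furan-4-yl 3-methylbutanoate
Conditions: second-generation Hoveyda–Grubbs catalyst (10 mol%), 1,4-benzoquinone (20 mol%), toluene (1 mM), 80 °C
Reagents that add atoms: none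
Why: Ring-closing metathesis between the C1 vinyl group (the only readily initiating olefin) and the 2-substituted acrolein closes the ten-membered ring with loss of ethene, and the enal forms with CHO trans to C2, the geometry favoured both in metathesis of 2-substituted acroleins and in a cis,cis-cyclodeca-1,5-diene.

**Compound list**

1 | (E)-but-2-enal | C/C=C/C=O | starting material
2 | tert-butyldimethyl(prop-2-yn-1-yloxy)silane | C#CCO[Si](C)(C)C(C)(C)C | starting material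
3 | (2E,4S)-7-[(tert-butyldimethylsilyl)oxy]hept-2-en-5-yn-4-ol | C/C=C/[C@H](O)C#CCO[Si](C)(C)C(C)(C)C | intermediate
4 | sodium salt of the five-membered alkoxy(vinyl)alanate from 3 (Al on C4 and on the C6 oxygen, two 2-methoxyethoxy ligands, 5S) | C/C=C/[C@@H]1O[Al-](OCCOC)(OCCOC)C(CO[Si](C)(C)C(C)(C)C)=C1.[Na+] | intermediate (not isolated)
5 | (2E,4S,5Z)-7-[(tert-butyldimethylsilyl)oxy]-6-iodohepta-2,5-dien-4-ol | C/C=C/[C@H](O)/C=C(/CO[Si](C)(C)C(C)(C)C)\I | intermediate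
6 | 2-(bromomethyl)prop-2-enoic acid | C=C(CBr)C(=O)O | starting material
7 | (2E,4S,5Z)-7-[(tert-butyldimethylsilyl)oxy]-6-iodohepta-2,5-dien-4-yl 2-(bromomethyl)prop-2-enoate | C=C(CBr)C(=O)O[C@@H](/C=C/C)/C=C(/CO[Si](C)(C)C(C)(C)C)\I | intermediate
8 | (5S)-3-(bromomethyl)-5-[(1Z)-3-[(tert-butyldimethylsilyl)oxy]-2-iodoprop-1-en-1-yl]furan-2(5H)-one | BrCC1=C[C@@H](/C=C(/CO[Si](C)(C)C(C)(C)C)\I)OC1=O | intermediate
9 | methyl 4,4-dimethoxybutanoate | COC(=O)CCC(OC)OC | starting material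
10 | 4,4-dimethoxybutanal | O=CCCC(OC)OC | intermediate
11 | {[(5S)-5-[(1Z)-3-[(tert-butyldimethylsilyl)oxy]-2-iodoprop-1-en-1-yl]-2-oxo-2,5-dihydrofuran-3-yl]methyl}zinc bromide | Br[Zn]CC1=C[C@@H](/C=C(/CO[Si](C)(C)C(C)(C)C)\I)OC1=O | intermediate (not isolated)
12 | (4R,5S)-4-[(1S)-1-hydroxy-4,4-dimethoxybutyl]-5-[(1Z)-3-[(tert-butyldimethylsilyl)oxy]-2-iodoprop-1-en-1-yl]-3-methylideneoxolan-2-one | C=C1C(=O)O[C@H](/C=C(/CO[Si](C)(C)C(C)(C)C)\I)[C@H]1[C@@H](O)CCC(OC)OC | intermediate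
13 | 3-methylbutanoic acid | CC(C)CC(=O)O | starting material
14 | (1R)-1-{(2S,3R)-2-[(1Z)-3-[(tert-butyldimethylsilyl)oxy]-2-iodoprop-1-en-1-yl]-4-methylidene-5-oxooxolan-3-yl}-4,4-dimethoxybutyl 3-methylbutanoate | C=C1C(=O)O[C@H](/C=C(/CO[Si](C)(C)C(C)(C)C)\I)[C@H]1[C@H](OC(=O)CC(C)C)CCC(OC)OC | intermediate
15 | (2R)-but-3-ene-1,2-diol | C=C[C@@H](O)CO | starting material
16 | (2R)-1-iodobut-3-en-2-ol | C=C[C@@H](O)CI | intermediate
17 | tert-butyl{[(2R)-1-iodobut-3-en-2-yl]oxy}dimethylsilane | C=C[C@@H](O[Si](C)(C)C(C)(C)C)CI | intermediate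
18 | {(2R)-2-[(tert-butyldimethylsilyl)oxy]but-3-en-1-yl}zinc iodide | C=C[C@@H](O[Si](C)(C)C(C)(C)C)C[Zn]I | intermediate (not isolated)
19 | (1R)-1-{(2R,3R)-2-[(1E,4S)-4-[(tert-butyldimethylsilyl)oxy]-2-{[(tert-butyldimethylsilyl)oxy]methyl}hexa-1,5-dien-1-yl]-4-methylidene-5-oxooxolan-3-yl}-4,4-dimethoxybutyl 3-methylbutanoate | C=C1C(=O)O[C@H](/C=C(/CO[Si](C)(C)C(C)(C)C)C[C@H](O[Si](C)(C)C(C)(C)C)C=C)[C@H]1[C@H](OC(=O)CC(C)C)CCC(OC)OC | intermediate
20 | (1R)-1-{(2R,3R)-2-[(1E,4S)-4-hydroxy-2-(hydroxymethyl)hexa-1,5-dien-1-yl]-4-methylidene-5-oxooxolan-3-yl}-4-oxobutyl 3-methylbutanoate | C=C1C(=O)O[C@H](/C=C(/CO)C[C@H](O)C=C)[C@H]1[C@H](OC(=O)CC(C)C)CCC=O | intermediate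
21 | (1R)-1-{(2R,3R)-2-[(1E,4S)-2-[(acetyloxy)methyl]-4-hydroxyhexa-1,5-dien-1-yl]-4-methylidene-5-oxooxolan-3-yl}-4-oxobutyl 3-methylbutanoate | C=C1C(=O)O[C@H](/C=C(/COC(C)=O)C[C@H](O)C=C)[C@H]1[C@H](OC(=O)CC(C)C)CCC=O | intermediate
22 | (1R)-1-{(2R,3R)-2-[(1E,4S)-2-[(acetyloxy)methyl]-4-hydroxyhexa-1,5-dien-1-yl]-4-methylidene-5-oxooxolan-3-yl}-3-formylbut-3-en-1-yl 3-methylbutanoate | C=C1C(=O)O[C@H](/C=C(/COC(C)=O)C[C@H](O)C=C)[C@H]1[C@H](OC(=O)CC(C)C)CC(=C)C=O | intermediate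
23 | (3aR,4R,6E,8S,10E,11aR)-10-[(acetyloxy)methyl]-6-formyl-8-hydroxy-3-methylidene-2-oxo-2,3,3a,4,5,8,9,11a-octahydrocyclodeca[b]furan-4-yl 3-methylbutanoate (CNP0524123.1) | C=C1C(=O)O[C@@H]2/C=C(/COC(C)=O)C[C@H](O)/C=C(/C=O)C[C@@H](OC(=O)CC(C)C)[C@@H]12 | target

**Step count and risks**

Total step count: 14. Longest linear sequence: 11 steps (steps 1–4, 6, 7, 10–14).

The three steps most likely to fail:

- **Step 7.** The C8 carbinol is hindered (next to the ring carbon C7), so the Mitsunobu reaction may eliminate or stall, and it relies on step 6 giving the 8S alcohol. The fallback sets out from 12 and comes back at 14. Oxidation with Dess–Martin periodinane (NaHCO3, CH2Cl2, 0 °C) gives the C8 ketone (4S,5S)-4-(4,4-dimethoxybutanoyl)-5-[(1Z)-3-(TBS-oxy)-2-iodoprop-1-en-1-yl]-3-methylideneoxolan-2-one F1. Reagent-controlled reduction with (S)-Me-CBS and catecholborane at −78 °C, with the ring carbon C7 as the large group, gives the 8R alcohol (4R,5S)-4-[(1R)-1-hydroxy-4,4-dimethoxybutyl]-5-[(1Z)-3-(TBS-oxy)-2-iodoprop-1-en-1-yl]-3-methylideneoxolan-2-one F2. Esterification of F2 with 13 (DIC, DMAP) proceeds with retention and gives 14. This redox detour also funnels any C8 epimer mixture from step 6.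

- **Step 10.** The β-silyloxy alkylzinc 18 may β-eliminate to butadiene, and zerovalent palladium may ionise the allylic lactone. The fallback sets out from 14 and comes back at 22; it builds C3–C2 first and adds C1 afterwards.
  - Negishi coupling of 14 with commercial (1,3-dioxolan-2-ylmethyl)zinc bromide, a stable β,β-dialkoxy alkylzinc, gives the C2 dioxolane analogue of 19 lacking C1 and the C2 silyl ether, F3.
  - LiBF4 in wet MeCN cleaves only the dimethyl acetal to give the C14 aldehyde F4.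
  - Eschenmoser's salt and Et3N give the 2-substituted acrolein F5.
  - HF·pyridine frees the C15 alcohol F6.
  - AcCl and collidine give the C15 acetate F7.
  - Aqueous TFA in CH2Cl2 at 0 °C opens the dioxolane to the C2 aldehyde F8.
  - A catalytic asymmetric Nozaki–Hiyama–Kishi vinylation (vinyl bromide, CrCl2, NiCl2 cat., Kishi chiral sulfonamide ligand, MeCN) adds C1 to the unhindered C2 aldehyde and sets 2S, giving 22.

- **Step 14.** Forming a trisubstituted enal inside a ten-membered ring by metathesis may be slow or give oligomers. The fallback sets out from 22 and comes back at 23. Luche reduction (NaBH4, CeCl3·7H2O, MeOH, −78 °C) converts the enal into the allylic alcohol (1R)-1-{(2R,3R)-2-[(1E,4S)-2-(acetoxymethyl)-4-hydroxyhexa-1,5-dien-1-yl]-4-methylidene-5-oxooxolan-3-yl}-3-(hydroxymethyl)but-3-en-1-yl 3-methylbutanoate F9. Its electron-richer 1,1-disubstituted olefin is a better metathesis partner, and ring closure with the same catalyst gives the macrocyclic diol, the 14-hydroxy analogue of the target, F10. Selective oxidation of the primary allylic alcohol (TEMPO, PhI(OAc)2, CH2Cl2) then gives 23.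

**Further compounds**

F1 | step 7 | (4S,5S)-4-(4,4-dimethoxybutanoyl)-5-[(1Z)-3-[(tert-butyldimethylsilyl)oxy]-2-iodoprop-1-en-1-yl]-3-methylideneoxolan-2-one | C=C1C(=O)O[C@H](/C=C(/CO[Si](C)(C)C(C)(C)C)\I)[C@H]1C(=O)CCC(OC)OC
F2 | step 7 | (4R,5S)-4-[(1R)-1-hydroxy-4,4-dimethoxybutyl]-5-[(1Z)-3-[(tert-butyldimethylsilyl)oxy]-2-iodoprop-1-en-1-yl]-3-methylideneoxolan-2-one | C=C1C(=O)O[C@H](/C=C(/CO[Si](C)(C)C(C)(C)C)\I)[C@H]1[C@H](O)CCC(OC)OC
F3 | step 10 | (1R)-1-{(2R,3R)-2-[(1E)-2-{[(tert-butyldimethylsilyl)oxy]methyl}-3-(1,3-dioxolan-2-yl)prop-1-en-1-yl]-4-methylidene-5-oxooxolan-3-yl}-4,4-dimethoxybutyl 3-methylbutanoate | C=C1C(=O)O[C@H](/C=C(/CO[Si](C)(C)C(C)(C)C)CC2OCCO2)[C@H]1[C@H](OC(=O)CC(C)C)CCC(OC)OC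
F4 | step 10 | (1R)-1-{(2R,3R)-2-[(1E)-2-{[(tert-butyldimethylsilyl)oxy]methyl}-3-(1,3-dioxolan-2-yl)prop-1-en-1-yl]-4-methylidene-5-oxooxolan-3-yl}-4-oxobutyl 3-methylbutanoate | C=C1C(=O)O[C@H](/C=C(/CO[Si](C)(C)C(C)(C)C)CC2OCCO2)[C@H]1[C@H](OC(=O)CC(C)C)CCC=O
F5 | step 10 | (1R)-1-{(2R,3R)-2-[(1E)-2-{[(tert-butyldimethylsilyl)oxy]methyl}-3-(1,3-dioxolan-2-yl)prop-1-en-1-yl]-4-methylidene-5-oxooxolan-3-yl}-3-formylbut-3-en-1-yl 3-methylbutanoate | C=C1C(=O)O[C@H](/C=C(/CO[Si](C)(C)C(C)(C)C)CC2OCCO2)[C@H]1[C@H](OC(=O)CC(C)C)CC(=C)C=O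
F6 | step 10 | (1R)-1-{(2R,3R)-2-[(1E)-3-(1,3-dioxolan-2-yl)-2-(hydroxymethyl)prop-1-en-1-yl]-4-methylidene-5-oxooxolan-3-yl}-3-formylbut-3-en-1-yl 3-methylbutanoate | C=C1C(=O)O[C@H](/C=C(/CO)CC2OCCO2)[C@H]1[C@H](OC(=O)CC(C)C)CC(=C)C=O
F7 | step 10 | (1R)-1-{(2R,3R)-2-[(1E)-2-[(acetyloxy)methyl]-3-(1,3-dioxolan-2-yl)prop-1-en-1-yl]-4-methylidene-5-oxooxolan-3-yl}-3-formylbut-3-en-1-yl 3-methylbutanoate | C=C1C(=O)O[C@H](/C=C(/COC(C)=O)CC2OCCO2)[C@H]1[C@H](OC(=O)CC(C)C)CC(=C)C=O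
F8 | step 10 | (1R)-1-{(2R,3R)-2-[(1E)-2-[(acetyloxy)methyl]-4-oxobut-1-en-1-yl]-4-methylidene-5-oxooxolan-3-yl}-3-formylbut-3-en-1-yl 3-methylbutanoate | C=C1C(=O)O[C@H](/C=C(/COC(C)=O)CC=O)[C@H]1[C@H](OC(=O)CC(C)C)CC(=C)C=O
F9 | step 14 | (1R)-1-{(2R,3R)-2-[(1E,4S)-2-[(acetyloxy)methyl]-4-hydroxyhexa-1,5-dien-1-yl]-4-methylidene-5-oxooxolan-3-yl}-3-(hydroxymethyl)but-3-en-1-yl 3-methylbutanoate | C=C1C(=O)O[C@H](/C=C(/COC(C)=O)C[C@H](O)C=C)[C@H]1[C@H](OC(=O)CC(C)C)CC(=C)CO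
F10 | step 14 | (3aR,4R,6E,8S,10E,11aR)-10-[(acetyloxy)methyl]-8-hydroxy-6-(hydroxymethyl)-3-methylidene-2-oxo-2,3,3a,4,5,8,9,11a-octahydrocyclodeca[b]furan-4-yl 3-methylbutanoate | C=C1C(=O)O[C@@H]2/C=C(/COC(C)=O)C[C@H](O)/C=C(/CO)C[C@@H](OC(=O)CC(C)C)[C@@H]12
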